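(Readings and results come from a simulation on assumed constants; scatter was added.)

If a catalyst acts in proportion to its amount, then at fixed charges of substrate and coupling partner loading and hours can be traded, and such flasks share one clock.

| flask | substrate | coupling partner | free catalyst | remark | time |
|---|---|---|---|---|---|
| teal | 0.50 M | 0.43 equiv | 2 mol% (in portions, 2) | run made earlier; portions every 3.0 h |  |
| grey | 0.50 M | 1.2 equiv | 2 mol% (in portions, 2) | run made earlier; portions every 3.0 h |  |
| amber | 0.29 M | 1.5 equiv | 2 mol% (in portions, 2) | run made earlier; portions every 3.0 h |  |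
| winter | 0.50 M | 1.50 equiv | 2 mol% (in portions, 2) | the portions of free catalyst follow each other after 3.0 h, the first at the start | 25 h |
| spring | 0.25 M | 0.490 equiv | 0.6 mol% (in portions, 2) | the portions of free catalyst follow each other after 3.0 h, the first at the start | 25 h |
| autumn | 0.50 M | 1.50 equiv | 1.2 mol% (in portions, 2) | the portions of free catalyst follow each other after 3.0 h, the first at the start | 25 h |
| noon | 0.50 M | 1.00 equiv | 0.6 mol% (in portions, 2) | the portions of free catalyst follow each other after 0.80 h, the first at the start | 25 h |
| dusk | 0.50 M | 1.50 equiv | 2 mol% (in portions, 2) | the portions of free catalyst follow each other after 5.0 h, the first at the start | 25 h |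

| run | time / h | product / % | substrate / % |
|---|---|---|---|
| teal | 2.00 | 1.4 | 98.5 |
| teal | 6.00 | 7.2 | 92.1 |
| teal | 12.0 | 15.6 | 83.3 |
| teal | 20.0 | 25.4 | 73.8 |
| grey | 4.00 | 6.4 | 92.8 |
| grey | 8.00 | 16.2 | 83.5 |
| grey | 12.0 | 25.4 | 73.7 |
| grey | 20.0 | 41.5 | 58.3 |
| amber | 1.33 | 0.8 | 98.6 |
| amber | 3.00 | 2.9 | 97.4 |
| amber | 8.00 | 12.0 | 86.7 |
| amber | 20.0 | 32.0 | 68.2 |

(each reading ± 0.5 percentage points)



- the flasks put in order of amount of product, in percent of the substrate charged, best first, at 25 h (winter / spring / autumn / noon / dusk)
- the amount of product, in percent of the substrate charged of the flask you put first, at 25 h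
- the amount of product, in percent of the substrate charged of the flask you put last, at 25 h

Amber supports the proportion: as read, its product grew at about twice the rate once the second portion was in. During the interval half the catalyst is present, so half the interval is lost:

θ = (loading / 2 mol%) × (t − interval / 2)

Here t is the time of reading. For winter this gives 23.5 h, which we call the full-strength time θ: the hours at 2 mol% that a flask has had.

Interval first. Dusk has 22.5 h, and grey, between its last two readings, made 2 percentage points in such an hour, so that is our gap between winter and dusk.

Time and partner next. Grey reached 41.5% at θ = 18.5 h. Scaling this to winter gives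

first round: 52.7%

Going round again, we let the hours past θ = 18.5 h run at grey's last rate, which is less than its mean rate, so

second round: 51.6%

Winter has more partner than grey, and at 20.0 h teal's 25.4% against grey's 41.5% shows partner lifting product, so we keep the first round.

Loading then. Autumn has 14.1 h, which on grey's curve gives 32.6%. Noon has 7.38 h, a little past grey's 16.2% at 6.50 h, but with less partner than grey, so we say about that.

Charges last. In spring the partner is the limiting reagent, at 0.122 M, less than teal's 0.215 M, and spring's substrate, at 0.25 M, is also below teal's 0.50 M. At θ = 7.05 h, spring should therefore lie below teal's 10.8%.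

The forecast gives winter > dusk > autumn > noon > spring, with 52% on top (47% to 57%) and 7% last (4% to 10%), judging that “the earlier full loading favours winter”. Our first round stands 0.70 points above its top figure.

The flasks give winter > dusk > autumn > noon > spring: winter 53.4%, dusk 51.5%, autumn 34.3%, noon 16.8%, spring 6.09%.

    catalyst intermediate C → free catalyst + product (k = 5.20 h⁻¹)
    coupling partner + catalyst intermediate A → catalyst intermediate B (k = 26.0 M⁻¹ h⁻¹)
    substrate + free catalyst ⇌ catalyst intermediate A (K = 1.10 M⁻¹, k = 32.0 M⁻¹ h⁻¹)
    catalyst intermediate B ⇌ catalyst intermediate C (K = 0.560, k = 82.0 h⁻¹)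

Winter at θ = 23.5 h leads dusk at θ = 22.5 h by 1.9 points. Winter read at 15.0 h, θ = 13.5 h, holds 32.8% product and 31.0% free catalyst, beside autumn's 34.3% and 31.5% at 25.0 h, θ = 14.1 h. In winter at 12.0 h, catalyst intermediate C falls back 28 times faster than it goes on to product, and catalyst intermediate A 1.8 times faster than it goes on. At 25.0 h winter's catalyst stands at 41.9% free catalyst, 32.9% catalyst intermediate B, 17.8% catalyst intermediate C and 7.35% catalyst intermediate A.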